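What is left in the cedar flask at 2.50 h? A reading of 48.6 % of its G, beside 48.8 % as J, and the split was much the same at 1.00 h.

all flasks: L 0.1 mol%

|  | G | D | remark | time |
|---|---|---|---|---|
| cedar | 31 mM | 0.50 equiv | run made earlier |  |
| maple | 43 mM | 0.50 equiv | run made earlier |  |
| alder | 68 mM | 0.50 equiv | run made earlier |  |
| violet | 31 mM | 0.500 equiv | everything together in a closed stirred flask, run for 2.5 h | 2.5 h |
| blue | 31 mM | 0.500 equiv | one stirred flow tank at steady state, fed with the mixture as stated, mean residence time 12.5 h |  |
| amber | 31 mM | 0.500 equiv (fed, over 2.00 h) | all but D at the start; D goes in evenly over 2.00 h, the run ends at 2.5 h | 2.5 h |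
| grey | 31 mM | 0.500 equiv | a single well-mixed tank run continuously and read at steady state, 2.5 h in it on average |  |

| run | time / h | J / % | G / % |
|---|---|---|---|
| cedar | 0.200 | 20.0 | 79.9 |
| cedar | 0.500 | 42.1 | 57.3 |
| cedar | 1.00 | 50.2 | 50.1 |
| cedar | 2.50 | 48.8 | 48.6 |
| maple | 0.417 | 45.7 | 52.8 |
| maple | 1.00 | 50.0 | 50.0 |
| maple | 2.00 | 49.8 | 49.0 |
| maple | 3.00 | 48.3 | 49.8 |
| alder | 0.417 | 50.1 | 49.9 |
| alder | 1.00 | 51.9 | 50.2 |
| alder | 2.00 | 52.1 | 49.8 |
| alder | 3.00 | 49.4 | 50.6 |

(standard deviation of a reading: 1 percentage point)

- the stated concentrations are those of everything mixed, before any reaction; amounts are the same in each set-up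
- the feed brings no volume worth counting
- the earlier runs were made in a closed, stirred flask

1. the set-up with the highest amount of J at the outlet or at the end, in percent of the G put in ("none" if the first two lie within 2 percentage points) (violet / blue / amber / grey / none)
2. amount of J at the outlet or at the end, in percent of the G put in, violet
3. amount of J at the outlet or at the end, in percent of the G put in, blue
4. amount of J at the outlet or at the end, in percent of the G put in, amber
5. amount of J at the outlet or at the end, in percent of the G put in, grey

Why does G stop there? The readings point to D. At 1.00 h the cedar readings of G and J add up to 100 %, so each G lost appears as one J, and J stands at 50.2 % with 0.50 equiv of D charged.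

So what is the rule? If one D makes one J, D is the limiting reagent, and 50.0 % of the G charged is the ceiling: the equivalents of D read as a fraction of the G charged. I use it as the zero of my scale and count each set-up by its shortfall below it.

Does dilution move it? The last alder and maple readings, 49.4 % and 48.3 %, stay near it, with a scatter of 1 percentage point.

Does violet get there in time? Cedar, with the same charge, was there by 1.00 h, which is earlier than violet's end.

And the weak spot, the tanks and the dosing? Between its first two readings cedar made J at 0.737 /h of the charge, while its shortfall stayed above 7.9 points. To stand at the ceiling, grey must turn over 0.200 /h, and amber's feed brings 0.250 /h, both slower than that rate. Blue asks for less than grey.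

But that rate is an average, and I assume a tank behaves like cedar at the same extent. So I commit to 50.0 % for violet, blue and amber, and to a shortfall under 7.9 points for grey. With two set-ups at the ceiling, the answer to best is none.

The forecast, made separately, gave 49.8 %, 49 %, 49.4 % and 45.5 % with best none, holding that “D is limiting, and J is stable once formed”.

The simulation gives violet 50.0 %, blue 50.0 %, amber 50.0 %, grey 49.9 %, and best none.

    Q ⇌ Z (K = 0.950, k = 2.50 /s)
    D + L → E (k = 2300 /M/s)
    G + E ⇌ Q (K = 13.0 /M, k = 44.0 /M/s)
    Z → L + J (k = 4.00 /s)

Grey's shortfall below the ceiling is 0.10 points, inside my bound. Amber still holds 0.320 % of its D at 2.00 h and 0 % at 2.50 h, with J at 50.0 %, on the ceiling. Now take the neighbouring amber flask with 0.850 equiv of D. Its ceiling is 85.0 %, above the J read in cedar at 1.00 h, so the cedar rate gives me no bound on a shortfall here. That flask gives 85.0 % of J, and 15 % of its G remains.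

(The earlier runs and the new flask are simulated on assumed constants.)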